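**Plan**
- Retrosynthesis: the C6–C7 bond is cut last, with C7=C8 carried as C7≡C8 so that C7 is a slim sp nucleophile; then C11'=C12' and C11=C12 (Wittig) and C9'=C10' (HWE); the C5/C6 oxygens are traced back to ketoisophorone.
- Forward: ketoisophorone gives the silylated C9 hydroxy ketone 7; (R)-α-ionone gives the ε-C15 phosphonium salt 15; the C6 enyne salt 18 and the C10 dialdehyde 19 give the C16 ynal 20; 15 + 20 give the C31 polyenyne 21.
- The lithium acetylide of 21 adds to 7 (C40 skeleton); hydroxyl-directed trans-hydroalumination gives E-C7=C8; desilylation gives the tetrol. Both rings are bought, none is formed.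
- Enabling feature: C6 of the trihydroxycyclohexane ring lies between quaternary C1 (gem-dimethyl) and quaternary C5 (methyl, oxygen) and carries the sp2 carbon C7. As a ketone it cannot enolise, and one face is closed by syn-axial methyls on C1 and C5.
- Stereochemistry: C3 and C3' by catalyst-controlled transfer hydrogenation (mirror-image catalysts); C5 by hydroxyl-directed epoxidation; C6 by axial attack anti to the C5 methyl; C6' from (R)-α-ionone. Alkene geometry comes from E-configured reagents, E-selective HWE, Wittig plus thermal relaxation, and trans-hydroalumination.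

Key step: step 16

Assumption: (R)-α-ionone of high ee, ketoisophorone, (2E)-3-methylpent-2-en-4-yn-1-ol and the C10 dialdehyde 19 are bought; the transfer hydrogenations are given the sense of the aryl ketone model, with the alkenyl arm as the π group.

**Ring ketone**

Step 1
Reactants: 1 ketoisophorone
Product: 2 (4S)-4-hydroxy-2,6,6-trimethylcyclohex-2-en-1-one
Conditions: RuCl[(S,S)-TsDPEN](p-cymene) (1 mol%), i-PrOH, rt
Reagents that add atoms: none
Why: Noyori asymmetric transfer hydrogenation should reduce only the open C4 carbonyl (C1 is flanked by the gem-dimethyl carbon and the methyl-bearing alkene carbon) and set the carbinol centre by catalyst control, the alkenyl arm taking the place of the aryl group in the CH/π model.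

Step 2
Reactants: 2 (4S)-4-hydroxy-2,6,6-trimethylcyclohex-2-en-1-one
Product: 3 (1S,5S,6S)-5-hydroxy-1,3,3-trimethyl-7-oxabicyclo[4.1.0]heptan-2-one (epoxide cis to OH)
Conditions: 30% H2O2, NaOH (0.3 equiv), MeOH, 0 °C
Reagents that add atoms: hydrogen peroxide OO
Why: Weitz–Scheffer epoxidation in which the free hydroxyl should steer the hydroperoxide by hydrogen bonding to its own face, which is also the axial trajectory at the β-carbon in the half-chair that keeps the hydroxyl pseudoequatorial (pseudoaxial it would clash with an axial methyl of the gem-dimethyl carbon), so the tertiary C–O centre is set cis to the carbinol.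

Step 3
Reactants: 3 cis-epoxy alcohol
Product: 4 (2S,4S)-2,6,6-trimethylcyclohexane-1,2,4-triol (mixture of C1 epimers)
Conditions: LiAlH4, THF, 0 °C to reflux; aqueous work-up
Reagents that add atoms: none
Why: LiAlH4 reduces the ketone and opens the trisubstituted epoxide by SN2 hydride attack at its secondary carbon, so the tertiary C–O bond and its configuration cis to the C4 hydroxyl are kept; the C1 carbinol epimers converge in step 5.

Step 4
Reactants: 4 triol
Product: 5 (2S,4S)-4-(tert-butyldimethylsilyloxy)-2,6,6-trimethylcyclohexane-1,2-diol (numbered as 4; C1 epimers)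
Conditions: TBSCl (1.05 equiv), imidazole, DMF, 0 °C
Reagents that add atoms: tert-butyldimethylsilyl chloride CC(C)(C)[Si](C)(C)Cl
Why: Silylation should be selective for the only unhindered secondary hydroxyl, since the other secondary hydroxyl lies between two fully substituted carbons and the third is tertiary.

Step 5
Reactants: 5 mono-TBS diol
Product: 6 (2S,4S)-4-(tert-butyldimethylsilyloxy)-2-hydroxy-2,6,6-trimethylcyclohexan-1-one
Conditions: (COCl)2, DMSO, CH2Cl2, −78 °C; Et3N, to 0 °C
Reagents that add atoms: none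
Why: Swern oxidation converts the one remaining secondary alcohol of both epimers into the ketone, leaves the tertiary alcohol alone and avoids the glycol cleavage that chelating oxidants can cause.

Step 6
Reactants: 6 α-hydroxy ketone
Product: 7 (2S,4S)-4-(tert-butyldimethylsilyloxy)-2,6,6-trimethyl-2-(trimethylsilyloxy)cyclohexan-1-one
Conditions: TMSOTf, 2,6-lutidine, CH2Cl2, −78 to 0 °C
Reagents that add atoms: trimethylsilyl triflate C[Si](C)(C)OS(=O)(=O)C(F)(F)F
Why: Silyl triflate silylation of the tertiary alcohol is clean here because the ketone has no α-hydrogen and cannot form a silyl enol ether.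

**ε-End C15 unit**

Step 7
Reactants: 8 (R)-α-ionone
Product: 9 ethyl (2E,4E)-3-methyl-5-[(1R)-2,6,6-trimethylcyclohex-2-en-1-yl]penta-2,4-dienoate
Conditions: triethyl phosphonoacetate, NaH, THF, 0 °C to rt; 2Z isomer removed by chromatography
Reagents that add atoms: triethyl phosphonoacetate CCOC(=O)CP(=O)(OCC)OCC
Why: Horner–Wadsworth–Emmons olefination of the methyl ketone should give mainly the 2E dienoate, and the weakly basic phosphonate anion does not touch the ring stereocentre.

Step 8
Reactants: 9 dienoate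
Product: 10 ethyl (2E,4E)-3-methyl-5-[(1R)-2,6,6-trimethyl-4-oxocyclohex-2-en-1-yl]penta-2,4-dienoate
Conditions: t-BuOOH, Rh2(cap)4 (1 mol%), K2CO3 (0.5 equiv), CH2Cl2, rt
Reagents that add atoms: tert-butyl hydroperoxide CC(C)(C)OO
Why: Radical allylic C–H oxidation should take the ring CH2 next to the trisubstituted alkene, as it does in α-ionone derivatives, because the doubly allylic ring C–H is tertiary and shielded by the gem-dimethyl group.

Step 9
Reactants: 10 ring enone
Product: 11 ethyl (2E,4E)-5-[(1R,4R)-4-hydroxy-2,6,6-trimethylcyclohex-2-en-1-yl]-3-methylpenta-2,4-dienoate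
Conditions: Ru[(R,R)-TsDPEN](p-cymene) amido complex (1 mol%), i-PrOH, rt, no added base
Reagents that add atoms: none
Why: Asymmetric transfer hydrogenation of a carbonyl with the same local environment as in step 1, now with the mirror-image catalyst, should set the carbinol (trans to the side chain) by catalyst control, while the dienoate is inert and base-free conditions protect the γ-stereocentre.

Step 10
Reactants: 11 allylic alcohol
Product: 12 ethyl (2E,4E)-5-[(1R,4R)-4-(tert-butyldimethylsilyloxy)-2,6,6-trimethylcyclohex-2-en-1-yl]-3-methylpenta-2,4-dienoate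
Conditions: TBSCl, imidazole, DMF, rt
Reagents that add atoms: tert-butyldimethylsilyl chloride CC(C)(C)[Si](C)(C)Cl
Why: Standard silylation of a secondary alcohol, which masks the acid-sensitive allylic hydroxyl for the following steps.

Step 11
Reactants: 12 silylated dienoate
Product: 13 (2E,4E)-5-[(1R,4R)-4-(tert-butyldimethylsilyloxy)-2,6,6-trimethylcyclohex-2-en-1-yl]-3-methylpenta-2,4-dien-1-ol
Conditions: DIBAL-H (2.2 equiv), CH2Cl2, −78 °C; Rochelle salt
Reagents that add atoms: none
Why: DIBAL-H reduces the conjugated ester to the allylic alcohol by 1,2-addition without touching the diene or the silyl ether.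

Step 12
Reactants: 13 dienol
Product: 15 [(2E,4E)-5-[(1R,4R)-4-(tert-butyldimethylsilyloxy)-2,6,6-trimethylcyclohex-2-en-1-yl]-3-methylpenta-2,4-dien-1-yl]triphenylphosphonium bromide, via allylic bromide 14 (not isolated)
Conditions: CBr4, PPh3, CH2Cl2, 0 °C; then PPh3, EtOAc, rt
Reagents that add atoms: carbon tetrabromide BrC(Br)(Br)Br; triphenylphosphine c1ccc(cc1)P(c1ccccc1)c1ccccc1
Why: Appel bromination under neutral conditions spares the allylic silyl ether that HBr-based salt formation would ionise, and SN2 quaternisation at the primary carbon gives the Wittig salt.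

**Chain assembly**

Step 13
Reactants: 16 (2E)-3-methylpent-2-en-4-yn-1-ol
Product: 18 [(2E)-3-methylpent-2-en-4-yn-1-yl]triphenylphosphonium bromide, via enyne bromide 17 (not isolated)
Conditions: CBr4, PPh3, CH2Cl2, 0 °C; then PPh3, toluene, rt
Reagents that add atoms: carbon tetrabromide BrC(Br)(Br)Br; triphenylphosphine c1ccc(cc1)P(c1ccccc1)c1ccccc1
Why: Appel bromination followed by SN2 quaternisation keeps the E-alkene and the free terminal alkyne.

Step 14
Reactants: 18 C6 enyne phosphonium salt; 19 (2E,4E,6E)-2,7-dimethylocta-2,4,6-trienedial (3 equiv)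
Product: 20 (2E,4E,6E,8E,10E)-2,7,11-trimethyltrideca-2,4,6,8,10-pentaen-12-ynal
Conditions: NaOMe, MeOH/CH2Cl2, 0 °C to rt; then heptane, 80 °C
Reagents that add atoms: none
Why: Wittig olefination of one aldehyde of the excess symmetrical dialdehyde forms C11=C12; the phosphonium α-hydrogen is far more acidic than the alkyne C–H, so no alkyne protection is needed, and heating relaxes the hindered 11Z isomer to E.

Step 15
Reactants: 15 ε-C15 phosphonium salt; 20 C16 ynal
Product: 21 all-E C31 polyenyne (3-O-TBS (3R,6R)-ε-ring carrying the chain from C7' to C8 that ends in the free C7≡C8–H alkyne, target numbering)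
Conditions: NaOMe, MeOH/CH2Cl2, rt, dark; then heptane, 80 °C
Reagents that add atoms: none
Why: Wittig olefination forms C11'=C12' as in classical carotenoid chain assembly; the secondary TBS ether and the terminal alkyne tolerate methoxide, and the hindered 11'Z isomer relaxes thermally to E.

**Union and endgame**

Step 16
Reactants: 21 C31 polyenyne; 7 silylated hydroxy ketone (1.5 equiv)
Product: 24 (3S,5S,6R,3'R,6'R)-3,3'-bis(tert-butyldimethylsilyloxy)-7,8-didehydro-5,6-dihydro-β,ε-carotene-5,6-diol, via lithium acetylide 22 (not isolated), via lithium alkoxide TMS ether 23 (not isolated)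
Conditions: n-BuLi (1.0 equiv), THF, −78 °C; 7, −78 to −20 °C; then MeOH, K2CO3 (cat.), 0 °C to rt
Reagents that add atoms: none
Why: n-BuLi removes the only acidic proton of 21 (the sp C7–H) and the lithium acetylide adds to the C6 carbonyl of 7, which has no α-hydrogen on either side (C1 carries two methyls, C5 carries methyl and OTMS), so enolisation cannot compete and the C6–C7 bond forms at the most congested carbon of the target. The closest known reaction type is the addition of lithium acetylides to 2,2,6-trisubstituted 4-silyloxycyclohexanones used to join ring and chain in carotenoid end-group work; no ring is closed. The new centre C6 is set by the substrate: in the chair that keeps 3-OTBS and 5-OTMS equatorial, the C5 methyl and one C1 methyl are syn-axial and close one face, so the slim sp nucleophile enters axially from the other face, anti to the C5 methyl, which places C7 cis to O5 and O3 and the new hydroxyl trans to O5, as in the target (6R here is only a descriptor change from 6S in 26). The step needs chemoselectivity, secured by the pKa gap between the alkyne C–H and all other C–H bonds and by the non-enolisable ketone used in excess, and facial selectivity, secured by the two axial methyls. Methanolysis in the same flask removes the tertiary TMS group wherever it sits after a possible 1,2 O-to-O silyl shift, so a single diol should be isolated.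

Step 17
Reactants: 24 C40 ynediol
Product: 25 (3S,5S,6S,3'R,6'R)-3,3'-bis(tert-butyldimethylsilyloxy)-5,6-dihydro-β,ε-carotene-5,6-diol (all-E)
Conditions: Red-Al (4 equiv), THF, 0 °C to rt; Rochelle salt
Reagents that add atoms: none
Why: Hydroxyl-directed trans-hydroalumination of the propargylic alcohol delivers hydride from the C6–O–Al unit to C7 and places aluminium on C8, so protonolysis should give only the E-C7=C8 alkene, while the rest of the polyene has no such internal hydride donor.

Step 18
Reactants: 25 bis-TBS ether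
Product: 26 (3S,5S,6S,3'R,6'R)-5,6-dihydro-β,ε-carotene-3,5,6,3'-tetrol (all-E), the target
Conditions: TBAF, THF, 0 °C to rt, dark
Reagents that add atoms: none
Why: Fluoride cleaves both secondary TBS ethers under non-acidic conditions that spare the tertiary allylic diol and the polyene.

**Compound list**
1 | ketoisophorone (2,6,6-trimethylcyclohex-2-ene-1,4-dione) | CC1=CC(=O)CC(C)(C)C1=O | starting material
2 | (4S)-4-hydroxy-2,6,6-trimethylcyclohex-2-en-1-one | O=C1C(C)=C[C@@H](O)CC1(C)C | intermediate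
3 | (1S,5S,6S)-5-hydroxy-1,3,3-trimethyl-7-oxabicyclo[4.1.0]heptan-2-one | O=C1C(C)(C)C[C@H](O)[C@@H]2O[C@]12C | intermediate
4 | (2S,4S)-2,6,6-trimethylcyclohexane-1,2,4-triol, C1 epimers (C1 left undefined) | OC1C(C)(C)C[C@H](O)C[C@]1(C)O | intermediate
5 | 4-O-TBS ether of 4, C1 epimers | OC1C(C)(C)C[C@H](O[Si](C)(C)C(C)(C)C)C[C@]1(C)O | intermediate
6 | (2S,4S)-4-(tert-butyldimethylsilyloxy)-2-hydroxy-2,6,6-trimethylcyclohexan-1-one | O=C1C(C)(C)C[C@H](O[Si](C)(C)C(C)(C)C)C[C@]1(C)O | intermediate
7 | (2S,4S)-4-(tert-butyldimethylsilyloxy)-2,6,6-trimethyl-2-(trimethylsilyloxy)cyclohexan-1-one | O=C1C(C)(C)C[C@H](O[Si](C)(C)C(C)(C)C)C[C@]1(C)O[Si](C)(C)C | intermediate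
8 | (R)-α-ionone | CC1=CCCC(C)(C)[C@H]1/C=C/C(C)=O | starting material
9 | ethyl (2E,4E)-3-methyl-5-[(1R)-2,6,6-trimethylcyclohex-2-en-1-yl]penta-2,4-dienoate | CC1=CCCC(C)(C)[C@H]1/C=C/C(C)=C/C(=O)OCC | intermediate
10 | ethyl (2E,4E)-3-methyl-5-[(1R)-2,6,6-trimethyl-4-oxocyclohex-2-en-1-yl]penta-2,4-dienoate | CC1=CC(=O)CC(C)(C)[C@H]1/C=C/C(C)=C/C(=O)OCC | intermediate
11 | ethyl (2E,4E)-5-[(1R,4R)-4-hydroxy-2,6,6-trimethylcyclohex-2-en-1-yl]-3-methylpenta-2,4-dienoate | CC1=C[C@H](O)CC(C)(C)[C@H]1/C=C/C(C)=C/C(=O)OCC | intermediate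
12 | TBS ether of 11 | CC1=C[C@H](O[Si](C)(C)C(C)(C)C)CC(C)(C)[C@H]1/C=C/C(C)=C/C(=O)OCC | intermediate
13 | (2E,4E)-5-[(1R,4R)-4-(tert-butyldimethylsilyloxy)-2,6,6-trimethylcyclohex-2-en-1-yl]-3-methylpenta-2,4-dien-1-ol | CC1=C[C@H](O[Si](C)(C)C(C)(C)C)CC(C)(C)[C@H]1/C=C/C(C)=C/CO | intermediate
14 | allylic bromide from 13 | CC1=C[C@H](O[Si](C)(C)C(C)(C)C)CC(C)(C)[C@H]1/C=C/C(C)=C/CBr | intermediate (not isolated)
15 | ε-C15 triphenylphosphonium bromide | CC1=C[C@H](O[Si](C)(C)C(C)(C)C)CC(C)(C)[C@H]1/C=C/C(C)=C/C[P+](c1ccccc1)(c1ccccc1)c1ccccc1.[Br-] | intermediate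
16 | (2E)-3-methylpent-2-en-4-yn-1-ol | C#C/C(C)=C/CO | starting material
17 | (3E)-5-bromo-3-methylpent-3-en-1-yne | C#C/C(C)=C/CBr | intermediate (not isolated)
18 | [(2E)-3-methylpent-2-en-4-yn-1-yl]triphenylphosphonium bromide | C#C/C(C)=C/C[P+](c1ccccc1)(c1ccccc1)c1ccccc1.[Br-] | intermediate
19 | (2E,4E,6E)-2,7-dimethylocta-2,4,6-trienedial | O=C/C(C)=C/C=C/C=C(C)/C=O | starting material
20 | (2E,4E,6E,8E,10E)-2,7,11-trimethyltrideca-2,4,6,8,10-pentaen-12-ynal | C#C/C(C)=C/C=C/C(C)=C/C=C/C=C(C)/C=O | intermediate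
21 | all-E C31 polyenyne with 3-O-TBS (3R,6R)-ε-ring and terminal C7≡C8–H | CC1=C[C@H](O[Si](C)(C)C(C)(C)C)CC(C)(C)[C@H]1/C=C/C(C)=C/C=C/C(C)=C/C=C/C=C(C)/C=C/C=C(C)/C#C | intermediate
22 | lithium acetylide of 21 | CC1=C[C@H](O[Si](C)(C)C(C)(C)C)CC(C)(C)[C@H]1/C=C/C(C)=C/C=C/C(C)=C/C=C/C=C(C)/C=C/C=C(C)/C#[C-].[Li+] | intermediate (not isolated)
23 | C40 lithium C6-alkoxide, 5-O-TMS, 3,3'-bis-O-TBS, 7,8-didehydro | CC1=C[C@H](O[Si](C)(C)C(C)(C)C)CC(C)(C)[C@H]1/C=C/C(C)=C/C=C/C(C)=C/C=C/C=C(C)/C=C/C=C(C)/C#C[C@]1([O-])C(C)(C)C[C@H](O[Si](C)(C)C(C)(C)C)C[C@]1(C)O[Si](C)(C)C.[Li+] | intermediate (not isolated)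
24 | (3S,5S,6R,3'R,6'R)-3,3'-bis(tert-butyldimethylsilyloxy)-7,8-didehydro-5,6-dihydro-β,ε-carotene-5,6-diol | CC1=C[C@H](O[Si](C)(C)C(C)(C)C)CC(C)(C)[C@H]1/C=C/C(C)=C/C=C/C(C)=C/C=C/C=C(C)/C=C/C=C(C)/C#C[C@]1(O)C(C)(C)C[C@H](O[Si](C)(C)C(C)(C)C)C[C@]1(C)O | intermediate
25 | (3S,5S,6S,3'R,6'R)-3,3'-bis(tert-butyldimethylsilyloxy)-5,6-dihydro-β,ε-carotene-5,6-diol | CC1=C[C@H](O[Si](C)(C)C(C)(C)C)CC(C)(C)[C@H]1/C=C/C(C)=C/C=C/C(C)=C/C=C/C=C(C)/C=C/C=C(C)/C=C/[C@]1(O)C(C)(C)C[C@H](O[Si](C)(C)C(C)(C)C)C[C@]1(C)O | intermediate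
26 | (3S,5S,6S,3'R,6'R)-5,6-dihydro-β,ε-carotene-3,5,6,3'-tetrol | CC1=C[C@H](O)CC(C)(C)[C@H]1/C=C/C(C)=C/C=C/C(C)=C/C=C/C=C(C)/C=C/C=C(C)/C=C/[C@]1(O)C(C)(C)C[C@H](O)C[C@]1(C)O | target

**Totals**
Total step count: 18.
Longest linear sequence: 10 steps (steps 7–12, then 15–18, from (R)-α-ionone).

**Steps most likely to fail, with fallbacks**

Step 16. The bulky polyenyl acetylide may add slowly or reversibly to the doubly neopentyl carbonyl, or the lithiated polyene may decay before it adds. The fallback moves the same bond formation to the C15 stage and sets out from 6 and 16. The dilithio derivative of 16 (2 n-BuLi per alcohol, used in excess, THF, −78 to 0 °C) adds to 6 with the same facial argument and gives (2E)-5-[(1R,2S,4S)-4-(tert-butyldimethylsilyloxy)-1,2-dihydroxy-2,6,6-trimethylcyclohexyl]-3-methylpent-2-en-4-yn-1-ol F1. Red-Al reduction of the propargylic alcohol gives the (2E,4E)-dienol F2. Appel bromination of the primary allylic hydroxyl (the tertiary hydroxyls do not react) gives the allylic bromide F3, and triphenylphosphine converts it into the C15 phosphonium bromide F4. In parallel, Wittig reaction of 15 with excess 19 (NaOMe) gives the C25 apo-aldehyde F5. Wittig reaction of F4 with F5 (NaOMe, MeOH/CH2Cl2, then thermal relaxation) forms C11=C12 and comes back to the route at 25, before step 18.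

Step 17. The hydride may attack or isomerise the long polyene, or the alanate may fail to form at the congested diol. The fallback makes C7 an alkenyl nucleophile and sets out from 21. Hydrozirconation of the terminal alkyne with Cp2Zr(H)Cl followed by iodine gives the (E)-vinyl iodide F6. Iodine–lithium exchange (t-BuLi, 2 equiv, Et2O/THF, −78 °C) gives the alkenyllithium F7, which adds to 7 from the same open face to give the lithium alkoxide TMS ether F8. Methanol with catalytic K2CO3 removes the TMS group, and the route is rejoined at 25, without 24 and without step 17.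

Step 2. The free hydroxyl may fail to steer the peroxide, so that the epoxide forms mainly on the face away from it. The fallback then uses that preference and corrects the secondary carbinol by inversion; it sets out from 1. Step 1 is run with the (R,R) catalyst to give (4R)-4-hydroxy-2,6,6-trimethylcyclohex-2-en-1-one F9. Epoxidation under the conditions of step 2 then gives the trans-epoxy alcohol (1S,5R,6S)-5-hydroxy-1,3,3-trimethyl-7-oxabicyclo[4.1.0]heptan-2-one F10, which already has the tertiary C–O centre of the target. Mitsunobu inversion (benzoic acid, PPh3, DIAD) gives the cis benzoate (1S,2S,6S)-4,4,6-trimethyl-5-oxo-7-oxabicyclo[4.1.0]heptan-2-yl benzoate F11. LiAlH4 as in step 3 cleaves the ester, reduces the ketone and opens the epoxide, and the route is rejoined at 4.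

Further compounds
F1 | step 16 | (2E)-5-[(1R,2S,4S)-4-(tert-butyldimethylsilyloxy)-1,2-dihydroxy-2,6,6-trimethylcyclohexyl]-3-methylpent-2-en-4-yn-1-ol | OC/C=C(C)/C#C[C@]1(O)C(C)(C)C[C@H](O[Si](C)(C)C(C)(C)C)C[C@]1(C)O
F2 | step 16 | (2E,4E)-5-[(1S,2S,4S)-4-(tert-butyldimethylsilyloxy)-1,2-dihydroxy-2,6,6-trimethylcyclohexyl]-3-methylpenta-2,4-dien-1-ol | OC/C=C(C)/C=C/[C@]1(O)C(C)(C)C[C@H](O[Si](C)(C)C(C)(C)C)C[C@]1(C)O
F3 | step 16 | allylic bromide from F2 | BrC/C=C(C)/C=C/[C@]1(O)C(C)(C)C[C@H](O[Si](C)(C)C(C)(C)C)C[C@]1(C)O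
F4 | step 16 | C15 triphenylphosphonium bromide of the trihydroxy ring end | [Br-].c1ccccc1[P+](c1ccccc1)(c1ccccc1)C/C=C(C)/C=C/[C@]1(O)C(C)(C)C[C@H](O[Si](C)(C)C(C)(C)C)C[C@]1(C)O
F5 | step 16 | all-E C25 apo-aldehyde with 3-O-TBS (3R,6R)-ε-ring and C12 aldehyde | CC1=C[C@H](O[Si](C)(C)C(C)(C)C)CC(C)(C)[C@H]1/C=C/C(C)=C/C=C/C(C)=C/C=C/C=C(C)/C=O
F6 | step 17 | (E)-vinyl iodide from 21 | CC1=C[C@H](O[Si](C)(C)C(C)(C)C)CC(C)(C)[C@H]1/C=C/C(C)=C/C=C/C(C)=C/C=C/C=C(C)/C=C/C=C(C)/C=C/I
F7 | step 17 | (E)-alkenyllithium from F6 | CC1=C[C@H](O[Si](C)(C)C(C)(C)C)CC(C)(C)[C@H]1/C=C/C(C)=C/C=C/C(C)=C/C=C/C=C(C)/C=C/C=C(C)/C=C/[Li]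
F8 | step 17 | C40 lithium C6-alkoxide, 5-O-TMS, 3,3'-bis-O-TBS, E-C7=C8 | CC1=C[C@H](O[Si](C)(C)C(C)(C)C)CC(C)(C)[C@H]1/C=C/C(C)=C/C=C/C(C)=C/C=C/C=C(C)/C=C/C=C(C)/C=C/[C@]1([O-])C(C)(C)C[C@H](O[Si](C)(C)C(C)(C)C)C[C@]1(C)O[Si](C)(C)C.[Li+]
F9 | step 2 | (4R)-4-hydroxy-2,6,6-trimethylcyclohex-2-en-1-one | O=C1C(C)=C[C@H](O)CC1(C)C
F10 | step 2 | (1S,5R,6S)-5-hydroxy-1,3,3-trimethyl-7-oxabicyclo[4.1.0]heptan-2-one | O=C1C(C)(C)C[C@@H](O)[C@@H]2O[C@]12C
F11 | step 2 | (1S,2S,6S)-4,4,6-trimethyl-5-oxo-7-oxabicyclo[4.1.0]heptan-2-yl benzoate | O=C1C(C)(C)C[C@H](OC(=O)c2ccccc2)[C@@H]2O[C@]12C
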